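A leftover is what I lean on: once the protic impurity and the whole charge of starting material have each taken their equal share of partner, 0.0140 M of partner stands over, so partner is the reagent in excess, but it falls as it reacts, and freezing it at one middle level, with open intermediate lost to it at a single first-order rate, is a rough device of mine and not a true pseudo-first-order case.

the same everywhere: capture agent 2.50 mM; protic impurity 1.00 mM
- north-east: starting material 0.050 M (fed, over 0.800 min); partner 0.0650 M; time 1.0 min; all but starting material at the start; starting material goes in evenly over 0.800 min, the run ends at 1.0 min
- north: starting material 0.050 M; partner 0.0650 M; time 1.0 min; everything together in a closed stirred flask, run for 1.0 min
- east: starting material 0.050 M; partner 0.0650 M (fed, over 0.800 min); time 1.0 min; all but partner at the start; partner goes in evenly over 0.800 min, the run ends at 1.0 min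
- west: starting material 0.050 M; partner 0.0650 M; a single well-mixed tank run continuously and read at steady state, 1.0 min in it on average

    open intermediate + capture agent → trapped intermediate (k1 = 35 /M/s)
    partner + protic impurity → quenched reagent (k2 = 55 /M/s)
    starting material → open intermediate (k3 = 0.041 /s)
    partner + open intermediate → target (k4 = 0.30 /M/s)

- the set-up with the highest amount of open intermediate at the outlet or at the end, in percent of the starting material put in ("none" if the first two lie within 2 percentage points) (north-east / north / east / west / none)
- amount of open intermediate at the outlet or at the end, in percent of the starting material put in, north-east
- amount of open intermediate at the outlet or at the end, in percent of the starting material put in, north
- amount of open intermediate at the outlet or at the end, in percent of the starting material put in, east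
- amount of open intermediate at the outlet or at the end, in percent of the starting material put in, west

- the stated concentrations are those of everything mixed, before any reaction; amounts are the same in each set-up
- the feed brings no volume worth counting
- run time (north-east): 1.0 min

Which numbers must I know well? The protic impurity matters little, since it can take hardly any of the partner. The capture constant matters little too, because the half-life of open intermediate by capture as charged, 0.13 min, is short against the run and shorter than its 0.59 min by partner; but the capture charge counts point for point, taking 5.00% of the starting material. The opening, with its half-life of 0.28 min, has made 91.5% in a closed flask by the reading. The partner step stands in an exponent, so a tenth off there moves the north amount by up to 11.7% of itself, and this is the number to get right.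

The drain is the rate at which partner, frozen midway between its level after the impurity and its level with half the starting material turned to target, removes open intermediate: 0.927 /min. Open intermediate is born about 0.407 min in, and what survives is the amount made, less capture, times exp(−drain × time under partner). In east partner climbs evenly until its feed ends, which shortens that time to 0.497 min. In north-east I put birth at half the feed plus half of 0.407 min, and west takes the tank form.

north: 49.9%

east: 54.6%

north-east: 47.3%

west: 34.3%

best: east

The forecast names east, with 49% in north-east, 46.5% in north, 54% in east and 35.3% in west, on the ground that “Feeding partner keeps it low while the intermediate builds”. It shares my winner but sets north-east above north, where I set it below.

The simulation gives east as best, with 46.8% in north-east, 47.2% in north, 54.1% in east and 35.3% in west.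

The capture charge is the thing to weigh carefully. A neighbour of east charged with 0.0063 M of capture agent, the other charges and the time held, has a capture share of 12.6%, and with the same drain of 0.927 /min and the same 0.497 min under partner I reckon 49.8% of open intermediate at 1.00 min. That neighbour flask gives 49.4% of open intermediate, with trapped intermediate at 12.6%.

The constants were drawn at random within sensible limits; the result is computed.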